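**Strategy**

Everything rests on excising C3 from ring B (the pyranone): C3 is the only ring-B carbon that carries just hydrogen, and it lies between the C2 carbonyl and the aryl-bearing C4. Without it, ring B contracts to the lactone of a 3-arylbenzofuran-2(3H)-one, assembled from a ring-A phenol and a ring-C mandelic acid. The key step puts C3 back as a dichlorocarbene carbon: addition across the enol double bond of the derived 2-silyloxybenzofuran and cyclopropane opening form the coumarin C2–C3 and C3–C4 bonds and the six-membered ring B in one operation. The precursor is the O-trimethylsilyl ketene acetal of the 7-benzyloxy-4,6-dimethoxy-3-(3,4-dimethoxyphenyl)benzofuranone; chlorine and benzyl are removed together at the end.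

Key step: step 7

Remark on the chemistry: the target is achiral; compounds 11, 12, 13 and 16 are racemic and need no stereocontrol. 2,4-Dimethoxyphenol is taken as the commercial entry to ring A, because formylation and Baeyer–Villiger oxidation then place the benzyl ether on the correct oxygen without a temporary protecting group.

**Route**

Step 1
Reactants: 1 2,4-dimethoxyphenol
Product: 3 2-hydroxy-3,5-dimethoxybenzaldehyde, via salicyl alcohol 2 (not isolated)
Conditions: MgCl2, Et3N, (CH2O)n, MeCN, reflux; then aq. HCl
Reagents that add atoms: paraformaldehyde (as formaldehyde) C=O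
Why: Magnesium-mediated ortho-formylation (Casnati–Skattebøl reaction): the chloromagnesium phenoxide of 1 delivers formaldehyde to C6, the only unsubstituted position ortho or para to the phenoxide oxygen, and the salicyl alkoxide 2 is oxidised by hydride transfer to a second formaldehyde, so a single regioisomer should form.

Step 2
Reactants: 3 2-hydroxy-3,5-dimethoxybenzaldehyde; 4 benzyl bromide
Product: 5 2-(benzyloxy)-3,5-dimethoxybenzaldehyde
Conditions: K2CO3, DMF, 60 °C
Reagents that add atoms: none
Why: Williamson etherification: carbonate deprotonates the hydrogen-bonded salicyl hydroxyl and the phenoxide displaces bromide from the primary benzylic halide 4, no other acidic or nucleophilic site being present.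

Step 3
Reactants: 5 2-(benzyloxy)-3,5-dimethoxybenzaldehyde
Product: 7 2-(benzyloxy)-3,5-dimethoxyphenol, via aryl formate 6 (not isolated)
Conditions: mCPBA, CH2Cl2, 0 °C to rt; aq. Na2S2O3/NaHCO3 wash; then cat. K2CO3, MeOH, rt
Reagents that add atoms: mCPBA (3-chloroperoxybenzoic acid) OOC(=O)c1cccc(Cl)c1
Why: Baeyer–Villiger oxidation of an ortho-alkoxybenzaldehyde (Dakin-type): in the Criegee adduct the aryl group, assisted by the ortho benzyloxy oxygen, migrates in preference to hydride, and formate 6 is cleaved by carbonate-catalysed methanolysis only after the peracid has been quenched, which protects the oxidation-prone phenol 7.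

Step 4
Reactants: 8 3,4-dimethoxybenzaldehyde
Product: 11 rac-3,4-dimethoxymandelic acid, via tribromomethyl carbinol 9 (not isolated), via dibromoepoxide 10 (not isolated)
Conditions: CHBr3, KOH, LiCl, dioxane–H2O, 0–10 °C; then aq. HCl
Reagents that add atoms: bromoform BrC(Br)Br; potassium hydroxide [K+].[OH-]
Why: Jocic–Reeve reaction: tribromomethanide adds to the aldehyde, the carbinolate of 9 closes to the gem-dibromoepoxide 10, and hydroxide opens 10 at the benzylic carbon on the way to the racemic α-hydroxy carboxylate, which is liberated on acidification.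

Step 5
Reactants: 7 2-(benzyloxy)-3,5-dimethoxyphenol; 11 rac-3,4-dimethoxymandelic acid
Product: 13 rac-7-(benzyloxy)-3-(3,4-dimethoxyphenyl)-4,6-dimethoxy-1-benzofuran-2(3H)-one, via diarylacetic acid 12 (not isolated)
Conditions: TsOH·H2O (10 mol %), ClCH2CH2Cl, 60 °C; 11 added in portions to a slight excess of 7
Reagents that add atoms: none
Why: Acid-catalysed Friedel–Crafts alkylation followed by lactonisation (the classical phenol–mandelic acid benzofuranone synthesis): the 3,4-dimethoxybenzylic cation from 11 attacks C6 of 7 (ortho to the hydroxyl, para to the 3-methoxy group), acid 12 closes to the five-membered lactone, and since attack at C4 cannot lactonise and is reversible for so electron-rich a diarylmethane, the sequence should drain to racemic 13.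

Step 6
Reactants: 13 rac-7-(benzyloxy)-3-(3,4-dimethoxyphenyl)-4,6-dimethoxy-1-benzofuran-2(3H)-one
Product: 14 {[7-(benzyloxy)-3-(3,4-dimethoxyphenyl)-4,6-dimethoxy-1-benzofuran-2-yl]oxy}trimethylsilane
Conditions: Me3SiOTf (1.2 equiv), Et3N (1.5 equiv), Et2O–toluene, 0 °C to rt; decantation from the triethylammonium triflate layer under Ar, evaporation, used at once
Reagents that add atoms: trimethylsilyl trifluoromethanesulfonate C[Si](C)(C)OS(=O)(=O)C(F)(F)F
Why: Soft enolisation: C3–H of 13 is acidified by the lactone carbonyl and two aryl groups, so Et3N with Me3SiOTf should silylate the enolate on oxygen to give the aromatic benzofuran silyl ketene acetal (the stereocentre disappears); the trimethylsilyl group is kept because it must depart as the chloride in step 7, and its hydrolytic lability is met by an entirely non-aqueous isolation.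

Step 7
Reactants: 14 {[7-(benzyloxy)-3-(3,4-dimethoxyphenyl)-4,6-dimethoxy-1-benzofuran-2-yl]oxy}trimethylsilane; 15 sodium trichloroacetate
Product: 18 8-(benzyloxy)-3-chloro-4-(3,4-dimethoxyphenyl)-5,7-dimethoxy-2H-chromen-2-one, via dichlorocyclopropane adduct 16 (not isolated), via 2-silyloxychromenylium chloride 17 (not isolated)
Conditions: Cl3CCO2Na (dried, 4 equiv, in portions), DME, reflux (85 °C), Ar; filtration, evaporation
Reagents that add atoms: none
Why: Proposed new method: thermal decarboxylation of 15 releases :CCl2 under neutral, aprotic conditions, and this electrophilic singlet carbene should add in a concerted [2+1] fashion to the most electron-rich π bond of 14, the tetrasubstituted ketene-acetal bond between furan C2 and C3, giving cyclopropane 16. The oxygen lone pairs on the former furan C2 then drive a disrotatory two-electron electrocyclic opening in which the endo chloride leaves and the old C2–C3 σ bond breaks, so the carbene carbon becomes C3 of the aromatic chromenylium ion 17, and chloride removes the silyl group as Me3SiCl to unveil the lactone carbonyl of 18. The closest known reactions are the dihalocarbene ring expansion of cyclic silyl enol ethers to 2-halo-2-enones and the Ciamician–Dennstedt conversion of indoles into 3-haloquinolines; neither has been shown on a lactone-derived 2-silyloxybenzofuran. Ring B is thus closed by ring expansion (cheletropic addition, then electrocyclic cleavage of the shared cyclopropane bond) and not by an exo or endo cyclisation, both new bonds (coumarin C2–C3 and C3–C4) being made in the carbene addition. No stereocentre survives, because the two cis-fused stereocentres of racemic 16 are erased on aromatisation. The step needs chemoselectivity for the enol double bond over the two alkoxyarenes and the benzylic C–H bonds, which the far higher nucleophilicity of the silyl ketene acetal should secure, and the absence of base avoids enolate C-dichloromethylation.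

Step 8
Reactants: 18 8-(benzyloxy)-3-chloro-4-(3,4-dimethoxyphenyl)-5,7-dimethoxy-2H-chromen-2-one
Product: 19 8-hydroxy-4-(3,4-dimethoxyphenyl)-5,7-dimethoxy-2H-chromen-2-one (8-hydroxy-5,7,3',4'-tetramethoxy-4-phenylcoumarin)
Conditions: 10% Pd/C, HCO2NH4, MeOH–THF, 50 °C
Reagents that add atoms: none
Why: Heterogeneous catalytic transfer hydrogenolysis: palladium hydride generated from formate cleaves the benzylic C–O bond and the activated vinylic C3–Cl bond (alpha to the lactone carbonyl), while the trisubstituted, aryl-conjugated C3=C4 bond should resist saturation under these mild conditions if the reaction is stopped once both groups are gone.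

**Compound list**

1 | 2,4-dimethoxyphenol | COc1ccc(O)c(OC)c1 | starting material
2 | 2-(hydroxymethyl)-4,6-dimethoxyphenol (salicyl alcohol, as its magnesium salt) | OCc1cc(OC)cc(OC)c1O | intermediate (not isolated)
3 | 2-hydroxy-3,5-dimethoxybenzaldehyde | COc1cc(C=O)c(O)c(OC)c1 | intermediate
4 | benzyl bromide | BrCc1ccccc1 | starting material
5 | 2-(benzyloxy)-3,5-dimethoxybenzaldehyde | COc1cc(C=O)c(OCc2ccccc2)c(OC)c1 | intermediate
6 | 2-(benzyloxy)-3,5-dimethoxyphenyl formate | COc1cc(OC=O)c(OCc2ccccc2)c(OC)c1 | intermediate (not isolated)
7 | 2-(benzyloxy)-3,5-dimethoxyphenol | COc1cc(O)c(OCc2ccccc2)c(OC)c1 | intermediate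
8 | 3,4-dimethoxybenzaldehyde | COc1ccc(C=O)cc1OC | starting material
9 | rac-2,2,2-tribromo-1-(3,4-dimethoxyphenyl)ethanol | COc1ccc(C(O)C(Br)(Br)Br)cc1OC | intermediate (not isolated)
10 | rac-2,2-dibromo-3-(3,4-dimethoxyphenyl)oxirane | COc1ccc(C2OC2(Br)Br)cc1OC | intermediate (not isolated)
11 | rac-2-(3,4-dimethoxyphenyl)-2-hydroxyacetic acid (3,4-dimethoxymandelic acid) | COc1ccc(C(O)C(=O)O)cc1OC | intermediate
12 | rac-2-[3-(benzyloxy)-2-hydroxy-4,6-dimethoxyphenyl]-2-(3,4-dimethoxyphenyl)acetic acid | COc1ccc(C(C(=O)O)c2c(O)c(OCc3ccccc3)c(OC)cc2OC)cc1OC | intermediate (not isolated)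
13 | rac-7-(benzyloxy)-3-(3,4-dimethoxyphenyl)-4,6-dimethoxy-1-benzofuran-2(3H)-one | COc1ccc(C2C(=O)Oc3c(OCc4ccccc4)c(OC)cc(OC)c23)cc1OC | intermediate
14 | {[7-(benzyloxy)-3-(3,4-dimethoxyphenyl)-4,6-dimethoxy-1-benzofuran-2-yl]oxy}trimethylsilane | C[Si](C)(C)Oc1oc2c(OCc3ccccc3)c(OC)cc(OC)c2c1-c1ccc(OC)c(OC)c1 | intermediate (key-step precursor)
15 | sodium trichloroacetate | [Na+].[O-]C(=O)C(Cl)(Cl)Cl | starting material
16 | rac-{[3-(benzyloxy)-1,1-dichloro-6b-(3,4-dimethoxyphenyl)-4,6-dimethoxy-1,6b-dihydro-1aH-cyclopropa[b][1]benzofuran-1a-yl]oxy}trimethylsilane (gem-dichlorocyclopropane across the former furan C2=C3 bond, cis-fused by necessity, racemic) | C[Si](C)(C)OC12Oc3c(OCc4ccccc4)c(OC)cc(OC)c3C1(c5ccc(OC)c(OC)c5)C2(Cl)Cl | intermediate (not isolated)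
17 | 8-(benzyloxy)-3-chloro-4-(3,4-dimethoxyphenyl)-5,7-dimethoxy-2-[(trimethylsilyl)oxy]chromenylium chloride | C[Si](C)(C)Oc1[o+]c2c(OCc3ccccc3)c(OC)cc(OC)c2c(-c4ccc(OC)c(OC)c4)c1Cl.[Cl-] | intermediate (not isolated)
18 | 8-(benzyloxy)-3-chloro-4-(3,4-dimethoxyphenyl)-5,7-dimethoxy-2H-chromen-2-one | COc1ccc(-c2c(Cl)c(=O)oc3c(OCc4ccccc4)c(OC)cc(OC)c23)cc1OC | intermediate (key-step product)
19 | 8-hydroxy-4-(3,4-dimethoxyphenyl)-5,7-dimethoxy-2H-chromen-2-one | COc1ccc(-c2cc(=O)oc3c(O)c(OC)cc(OC)c23)cc1OC | target

**Step count and risks**

Total steps: 8. Longest linear sequence: 7 steps (steps 1, 2, 3, 5, 6, 7, 8); step 4 is a one-step side branch.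

Steps most likely to fail:

1. Step 7 (proposed new method). The carbene may fail to engage the hindered tetrasubstituted enol double bond before adventitious moisture desilylates the ketene acetal, or the adduct may be diverted into C-dichloromethylation. Fallback by known chemistry, a Pechmann condensation that builds ring B directly, setting out from phenol 7. Phenol 7 and commercial ethyl 3-(3,4-dimethoxyphenyl)-3-oxopropanoate in CF3CO2H at room temperature should give 8-(benzyloxy)-4-(3,4-dimethoxyphenyl)-5,7-dimethoxy-2H-chromen-2-one F1. Only C6 of 7 is a free ortho position, so the lactone can close in one sense only, and premature loss of benzyl would be harmless. Hydrogenolysis of F1 (H2, Pd/C, EtOAc, rt) comes back to the route at target 19.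

2. Step 5. The benzylic cation may alkylate C4 of 7 irreversibly, the benzyl ether may be cleaved or transferred under acid, or 11 may self-condense through its own electron-rich ring. Fallback, setting out from 7, with the aryl–C3 bond made under chelation control. The bromomagnesium phenoxide of 7 (EtMgBr, toluene–CH2Cl2) is combined with commercial ethyl 2-(3,4-dimethoxyphenyl)-2-oxoacetate. The magnesium-templated, ortho-specific hydroxyalkylation and lactonisation on acidic work-up should give rac-7-(benzyloxy)-3-(3,4-dimethoxyphenyl)-3-hydroxy-4,6-dimethoxy-1-benzofuran-2(3H)-one F2. Ionic deoxygenation of F2 (Et3SiH, CF3CO2H, CH2Cl2, 0 °C) rejoins the route at benzofuranone 13.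

3. Step 8. The palladium surface may saturate the C3=C4 bond, or the reaction may stall after only one of the two cleavages. Fallback from 18, with the two cleavages separated and no hydrogenation surface. BCl3 with pentamethylbenzene (CH2Cl2, −78 °C) should remove the benzyl group as a scavenged cation, leaving the methyl ethers, to give 3-chloro-4-(3,4-dimethoxyphenyl)-8-hydroxy-5,7-dimethoxy-2H-chromen-2-one F3. Homogeneous hydrodechlorination of F3 (Pd(OAc)2, 2-dicyclohexylphosphino-2',6'-dimethoxybiphenyl, HCO2Na, DMF, 80 °C) returns at target 19; here zerovalent palladium inserts into the activated vinylic C–Cl bond and formate supplies hydride.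

Further compounds
F1 | step 7 | 8-(benzyloxy)-4-(3,4-dimethoxyphenyl)-5,7-dimethoxy-2H-chromen-2-one | COc1ccc(-c2cc(=O)oc3c(OCc4ccccc4)c(OC)cc(OC)c23)cc1OC
F2 | step 5 | rac-7-(benzyloxy)-3-(3,4-dimethoxyphenyl)-3-hydroxy-4,6-dimethoxy-1-benzofuran-2(3H)-one | COc1ccc(C2(O)C(=O)Oc3c(OCc4ccccc4)c(OC)cc(OC)c23)cc1OC
F3 | step 8 | 3-chloro-4-(3,4-dimethoxyphenyl)-8-hydroxy-5,7-dimethoxy-2H-chromen-2-one | COc1ccc(-c2c(Cl)c(=O)oc3c(O)c(OC)cc(OC)c23)cc1OC
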